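The readings are simulated for substances that don't exist, and the scatter is random.

- The constants of this flask are not given, so the reckoning starts from the shape of the two earlier curves.

| setting | theta | zeta | alpha |
|---|---|---|---|
| substrate | 0.0800 M | 0.0800 M | 0.0800 M |
| coupling partner | 0.240 M | 0.120 M | 0.0370 M |
| catalyst | 0.00800 M | 0.00800 M | 0.00800 M |
| time |  |  | 99 s |

| run | time / s | [product] / M |
|---|---|---|
| theta run | 4.0 | 4 × 10⁻⁴ |
| theta run | 6.3 | 0.0012 |
| theta run | 9.9 | 0.0011 |
| theta run | 16 | 0.0016 |
| theta run | 25 | 0.0038 |
| theta run | 39 | 0.0081 |
| theta run | 63 | 0.0170 |
| theta run | 99 | 0.0342 |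
| zeta run | 4.0 | 4 × 10⁻⁴ |
| zeta run | 6.3 | 0 |
| zeta run | 9.9 | 0.0013 |
| zeta run | 16 | 9 × 10⁻⁴ |
| zeta run | 25 | 0.0021 |
| zeta run | 39 | 0.0046 |
| zeta run | 63 | 0.0091 |
| zeta run | 99 | 0.0181 |

(scatter of a reading: 6 × 10⁻⁴ M)

- the exponent of [coupling partner] in the starting rate at the charge of the theta run (at the point where two percent of the substrate have become product)
- product in the alpha run at 99 s, as a share of the substrate charged

- Overall: substrate + coupling partner -> product, with catalyst as catalyst.
- Constant volume, constant temperature.
- Readings of a species count what is bound in complexes too.
- "The second partner" is coupling partner.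
- An order is taken over about fifteen percent of the charge, up and down.

- The theta curve starts flat: up to 16 s it averages 1.00 × 10⁻⁴ M s⁻¹, a reading with wide scatter. Between 63 s and 99 s its slope is 4.78 × 10⁻⁴ M s⁻¹, steeper, so the curve bends upward, an induction period.
- The ceiling of the theta run is 0.0800 M, the smaller charge. The last reading stands at 42.8 % of it, and the readings show no knee up to there.
- From 25 s to 99 s, theta product grows as time to the power 1.60, the time exponent. At 99 s, the theta run, with twice the [coupling partner] of the zeta run, gives product that scales as [coupling partner] to the power 0.918, the fixed-time exponent.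
- Two flasks on such curves reach the same product at different times, and the flask with more partner gets there sooner. The rate at that product is the time exponent times product over time, so it scales as [coupling partner] to the fixed-time exponent divided by the time exponent. That quotient, 0.575, is the order at fixed product.
- The order asked is taken at a fixed product, 0.00160 M, so this reckoning commits to 0.575, lower than the fixed-time exponent.
- The alpha question is asked at a fixed time, the time of the last theta reading, so the fixed-time exponent serves there. It scales the theta product to 0.00615 M, or 7.68 % of the substrate. In the alpha run the coupling partner is the limiting reagent, with a ceiling of 46.2 %.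
- The forecast gives 0.9 and 8 %, and says: “The ratio stays fairly constant, so the lag barely depends on the partner.” Its order differs from the 0.575 reckoned here.
- The flask gives 0.54 and 7.52 %.

    active catalyst + substrate ⇌ catalyst-substrate complex, settled at all times (6.280 M⁻¹)
    catalyst-substrate complex + coupling partner → product + active catalyst + by-product (1.660 M⁻¹ s⁻¹)
    catalyst → active catalyst (0.01220 s⁻¹)

- Because catalyst turns only slowly into active catalyst, the theta charge shows an order of 0.54, lower than the 1.0 it shows without that slowness. The order at fixed product carries to the zeta run, which holds half the [coupling partner] of the theta run, and it predicts a zeta-to-theta rate ratio of 0.671 at equal product. Where two percent of the substrate of the theta run have turned, the zeta run's rate of 1.3 × 10⁻⁴ M s⁻¹ and the theta run's rate of 1.9 × 10⁻⁴ M s⁻¹ stand in a ratio of 0.684.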